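**Retrosynthetic overview**

- Labels used in the text (target numbering; compound names keep their own locants): ring C1 (CHOAc), C2 (CH2), C3 (CHBr), C4 (CMe2), C5 (=CH), C6 (=C); side chain C7 (CHBr), C8 (CH2Cl).
- Feature: the C1 acetate is allylic to the ring alkene C5=C6 and sits beside the branched alkene carbon C6. The only ring is therefore a masked 2-bromocyclohex-2-enyl acetate, the solvolysis product of a gem-dibromobicyclo[3.1.0]hexane.
- Key disconnection: silver acetate opens the cyclopropane bond between C1 and C5 of the dibromocarbene adduct of a silyloxycyclopentene, forming C1–OAc, C5=C6 and the six-membered ring.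
- After the key step: the C3 bromide by Appel inversion of the liberated alcohol; C7–C8 by Stille coupling of the C6 vinyl bromide with a 1-ethoxyvinylstannane, chlorination to the chloromethyl ketone, CBS reduction and Appel inversion at C7.
- Ring order: cyclopentane (purchased dione), then cyclopropane (carbene addition), then cyclohexene (ring expansion).

Key step: step 6

Assumption: the sense of induction of both oxazaborolidine reductions is assigned from the standard CBS model (quaternary or alkenyl arm as the large group); if a substrate responds in the opposite sense, the antipodal catalyst is used.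

**Route**

Step 1
Reactants: 1 2,2-dimethylcyclopentane-1,3-dione
Product: 2 (3R)-3-hydroxy-2,2-dimethylcyclopentan-1-one
Conditions: (S)-Me-CBS oxazaborolidine (15 mol %), catecholborane (1.0 equiv), CH2Cl2/toluene, −78 → −40 °C; then MeOH
Reagents that add atoms: none
Why: Corey–Bakshi–Shibata reduction in which the two carbonyl groups of 1 are homotopic, so only a carbonyl face has to be chosen, and with the quaternary carbon as the large arm the (S)-catalyst should give the (R)-carbinol while one equivalent of hydride limits diol formation.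

Step 2
Reactants: 2 (3R)-3-hydroxy-2,2-dimethylcyclopentan-1-one
Product: 3 (3R)-2,2-dimethyl-3-(triisopropylsilyloxy)cyclopentan-1-one
Conditions: TIPSOTf, 2,6-lutidine, CH2Cl2, 0 °C → rt
Reagents that add atoms: triisopropylsilyl trifluoromethanesulfonate, CC(C)[Si](C(C)C)(C(C)C)OS(=O)(=O)C(F)(F)F
Why: Silylation of a hindered secondary alcohol with the silyl triflate leaves the carbinol center untouched and gives an ether that should tolerate organolithium, alkoxide and warm acetic acid in steps 4 to 6.

Step 3
Reactants: 3 (3R)-2,2-dimethyl-3-(triisopropylsilyloxy)cyclopentan-1-one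
Product: 4 tosylhydrazone of 3, (E)-configured at C=N
Conditions: TsNHNH2, PPTS (cat.), EtOH, 60 °C
Reagents that add atoms: p-toluenesulfonyl hydrazide, Cc1ccc(cc1)S(=O)(=O)NN
Why: Hydrazone condensation should place the sulfonamide anti to the quaternary carbon, that is syn to the only α-methylene, as the Shapiro reaction requires.

Step 4
Reactants: 4 tosylhydrazone of 3
Product: 6 (4R)-3,3-dimethyl-4-(triisopropylsilyloxy)cyclopent-1-ene, via vinyllithium 5 (not isolated)
Conditions: n-BuLi (3 equiv), TMEDA, THF, −78 → 0 °C; then H2O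
Reagents that add atoms: none
Why: Shapiro reaction in which deprotonation at N–H and at the single α-methylene, then loss of sulfinate and dinitrogen, gives the vinyllithium, which is protonated to the only possible alkene without touching the silyloxy-bearing center.

Step 5
Reactants: 6 (4R)-3,3-dimethyl-4-(triisopropylsilyloxy)cyclopent-1-ene; 7 bromoform
Product: 8 (1R,3R,5R)-6,6-dibromo-2,2-dimethyl-3-(triisopropylsilyloxy)bicyclo[3.1.0]hexane (cyclopropane anti to the silyloxy group)
Conditions: CHBr3, KOtBu, pentane, −10 °C → rt; product kept at or below rt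
Reagents that add atoms: bromoform (7), BrC(Br)Br
Why: Doering–Hoffmann dibromocarbene cycloaddition is stereospecifically cis across the ring alkene and should occur mainly anti to the silyloxy group, while any syn adduct is carried on because it converges in step 6.

Step 6
Reactants: 8 (1R,3R,5R)-6,6-dibromo-2,2-dimethyl-3-(triisopropylsilyloxy)bicyclo[3.1.0]hexane
Product: 10 (1R,5R)-2-bromo-4,4-dimethyl-5-(triisopropylsilyloxy)cyclohex-2-en-1-yl acetate, via 2-bromoallyl cation 9 (not isolated)
Conditions: AgOAc (2.5 equiv), AcOH, 50 °C, dark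
Reagents that add atoms: silver acetate, CC(=O)[O-].[Ag+]
Why: Monovalent silver removes the bromide of 8 that lies over the five-membered ring while the cyclopropane bond between the two bridgehead carbons (C1–C5) opens in a disrotatory two-electron electrocyclic process (Woodward–Hoffmann–DePuy rule), giving the ring-held 2-bromoallyl cation 9 whose central carbon is the former carbene carbon C6, and solvent acetate then bonds to C1. The closest known reaction type is the silver-promoted solvolytic ring expansion of 6,6-dibromobicyclo[3.1.0]hexanes to 2-bromocyclohex-2-enyl acetates. The six-membered ring is not closed from a chain; it arises by one-carbon expansion of the cyclopentane as the shared cyclopropane bond breaks. The new stereocenter C1 is controlled by the C3 silyloxy group: pseudo-axial capture syn to it would meet a 1,3-diaxial clash with the triisopropylsilyl ether, so acetate should add on the conformer holding that group equatorial and end up trans to it (1R). The step needs capture at C1 and not at C5, which the neopentyl shielding of C5 by the C4 gem-dimethyl group should secure, and both cyclopropane diastereomers give the same cation.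

Step 7
Reactants: 10 (1R,5R)-2-bromo-4,4-dimethyl-5-(triisopropylsilyloxy)cyclohex-2-en-1-yl acetate
Product: 11 (1R,5R)-2-bromo-5-hydroxy-4,4-dimethylcyclohex-2-en-1-yl acetate
Conditions: HF·pyridine, THF/pyridine, 0 °C → rt
Reagents that add atoms: none
Why: Fluoride-driven Si–O cleavage under buffered acidic conditions should spare the allylic acetate and the vinyl bromide, and the trans relation of the two oxygens prevents acyl migration.

Step 8
Reactants: 11 (1R,5R)-2-bromo-5-hydroxy-4,4-dimethylcyclohex-2-en-1-yl acetate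
Product: 12 (1R,5S)-2,5-dibromo-4,4-dimethylcyclohex-2-en-1-yl acetate
Conditions: CBr4, PPh3, toluene, rt → 65 °C
Reagents that add atoms: carbon tetrabromide, BrC(Br)(Br)Br
Why: Appel reaction in which bromide attacks the phosphorus-activated C3 from the face opposite the leaving oxygen (SN2, R → S, now cis to the C1 acetate), best through the half-chair with the C–O bond axial, a displacement known for axial 2,2-dimethylcyclohexanols despite the adjacent quaternary carbon.

Step 9
Reactants: 12 (1R,5S)-2,5-dibromo-4,4-dimethylcyclohex-2-en-1-yl acetate; 13 tributyl(1-ethoxyvinyl)stannane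
Product: 14 (1R,5S)-5-bromo-2-(1-ethoxyethenyl)-4,4-dimethylcyclohex-2-en-1-yl acetate
Conditions: Pd(PPh3)4 (5 mol %), toluene, 90 °C; chromatography on Et3N-deactivated silica
Reagents that add atoms: tributyl(1-ethoxyvinyl)stannane (13), CCOC(=C)[Sn](CCCC)(CCCC)CCCC
Why: Stille coupling in which zerovalent palladium inserts into the alkenyl C–Br bond far faster than into the hindered secondary alkyl bromide, so the C6–C7 bond forms with all stereocenters untouched.

Step 10
Reactants: 14 (1R,5S)-5-bromo-2-(1-ethoxyethenyl)-4,4-dimethylcyclohex-2-en-1-yl acetate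
Product: 15 (1R,5S)-5-bromo-2-(chloroacetyl)-4,4-dimethylcyclohex-2-en-1-yl acetate
Conditions: NCS, THF/H2O (4:1), 0 °C
Reagents that add atoms: N-chlorosuccinimide, O=C1CCC(=O)N1Cl; water, O
Why: Electrophilic chlorination of the enol ether at its terminal carbon C8, water capture at C7 and loss of ethanol is the standard conversion of a 1-alkoxyvinyl group into a halomethyl ketone, and the hindered ring alkene and the other halides should be inert.

Step 11
Reactants: 15 (1R,5S)-5-bromo-2-(chloroacetyl)-4,4-dimethylcyclohex-2-en-1-yl acetate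
Product: 16 (1R,5S)-5-bromo-2-[(1R)-2-chloro-1-hydroxyethyl]-4,4-dimethylcyclohex-2-en-1-yl acetate
Conditions: (R)-Me-CBS oxazaborolidine (20 mol %), catecholborane (1.5 equiv), toluene/CH2Cl2, −78 °C; then MeOH, neutral work-up
Reagents that add atoms: none
Why: CBS reduction of an α-chloro enone with the alkenyl arm as the large group and CH2Cl as the small group should give the (R)-chlorohydrin under reagent control, and catecholborane at low temperature avoids hydroboration, 1,4-reduction and ester reduction.

Step 12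
Reactants: 16 (1R,5S)-5-bromo-2-[(1R)-2-chloro-1-hydroxyethyl]-4,4-dimethylcyclohex-2-en-1-yl acetate
Product: 17 (1R,5S)-5-bromo-2-[(1S)-1-bromo-2-chloroethyl]-4,4-dimethylcyclohex-2-en-1-yl acetate
Conditions: CBr4, PPh3, CH2Cl2, −20 → 0 °C
Reagents that add atoms: carbon tetrabromide, BrC(Br)(Br)Br
Why: Appel bromination with SN2 inversion at C7 (R alcohol → S bromide), where allylic transposition would require attack at the neopentyl C5 and the β-chlorine disfavours ionisation, so direct displacement should dominate.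

**Compound list**

1 | 2,2-dimethylcyclopentane-1,3-dione | CC1(C)C(=O)CCC1=O | starting material
2 | (3R)-3-hydroxy-2,2-dimethylcyclopentan-1-one | O=C1CC[C@@H](O)C1(C)C | intermediate
3 | (3R)-2,2-dimethyl-3-(triisopropylsilyloxy)cyclopentan-1-one | O=C1CC[C@@H](O[Si](C(C)C)(C(C)C)C(C)C)C1(C)C | intermediate
4 | tosylhydrazone of 3, (E) at C=N | Cc1ccc(cc1)S(=O)(=O)N/N=C1\CC[C@@H](O[Si](C(C)C)(C(C)C)C(C)C)C1(C)C | intermediate
5 | [(4R)-5,5-dimethyl-4-(triisopropylsilyloxy)cyclopent-1-en-1-yl]lithium | [Li]C1=CC[C@@H](O[Si](C(C)C)(C(C)C)C(C)C)C1(C)C | intermediate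
6 | (4R)-3,3-dimethyl-4-(triisopropylsilyloxy)cyclopent-1-ene | C1=CC[C@@H](O[Si](C(C)C)(C(C)C)C(C)C)C1(C)C | intermediate
7 | bromoform | BrC(Br)Br | starting material
8 | (1R,3R,5R)-6,6-dibromo-2,2-dimethyl-3-(triisopropylsilyloxy)bicyclo[3.1.0]hexane | BrC1(Br)[C@@H]2C[C@@H](O[Si](C(C)C)(C(C)C)C(C)C)C(C)(C)[C@H]12 | intermediate
9 | (5R)-2-bromo-4,4-dimethyl-5-(triisopropylsilyloxy)cyclohex-2-en-1-ylium (2-bromoallyl cation) | [CH+]1C[C@@H](O[Si](C(C)C)(C(C)C)C(C)C)C(C)(C)C=C1Br | intermediate
10 | (1R,5R)-2-bromo-4,4-dimethyl-5-(triisopropylsilyloxy)cyclohex-2-en-1-yl acetate | CC(=O)O[C@@H]1C[C@@H](O[Si](C(C)C)(C(C)C)C(C)C)C(C)(C)C=C1Br | intermediate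
11 | (1R,5R)-2-bromo-5-hydroxy-4,4-dimethylcyclohex-2-en-1-yl acetate | CC(=O)O[C@@H]1C[C@@H](O)C(C)(C)C=C1Br | intermediate
12 | (1R,5S)-2,5-dibromo-4,4-dimethylcyclohex-2-en-1-yl acetate | CC(=O)O[C@@H]1C[C@H](Br)C(C)(C)C=C1Br | intermediate
13 | tributyl(1-ethoxyvinyl)stannane | CCOC(=C)[Sn](CCCC)(CCCC)CCCC | starting material
14 | (1R,5S)-5-bromo-2-(1-ethoxyethenyl)-4,4-dimethylcyclohex-2-en-1-yl acetate | CC(=O)O[C@@H]1C[C@H](Br)C(C)(C)C=C1C(=C)OCC | intermediate
15 | (1R,5S)-5-bromo-2-(chloroacetyl)-4,4-dimethylcyclohex-2-en-1-yl acetate | CC(=O)O[C@@H]1C[C@H](Br)C(C)(C)C=C1C(=O)CCl | intermediate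
16 | (1R,5S)-5-bromo-2-[(1R)-2-chloro-1-hydroxyethyl]-4,4-dimethylcyclohex-2-en-1-yl acetate | CC(=O)O[C@@H]1C[C@H](Br)C(C)(C)C=C1[C@@H](O)CCl | intermediate
17 | (1R,5S)-5-bromo-2-[(1S)-1-bromo-2-chloroethyl]-4,4-dimethylcyclohex-2-en-1-yl acetate | CC(=O)O[C@@H]1C[C@H](Br)C(C)(C)C=C1[C@H](Br)CCl | target

**Step count and risks**

Total steps: 12. Longest linear sequence: 12 steps (1 to 17).

Steps most likely to fail:

1. Step 6. Acetate capture at C1 may show poor facial selectivity, and proton loss from the cation to a diene may compete. Fallback: C1 is set by a reagent instead of by the substrate. Setting out from 8, the ring expansion is run with AgClO4 in aqueous acetone so that water is the nucleophile, giving (5R)-2-bromo-4,4-dimethyl-5-(triisopropylsilyloxy)cyclohex-2-en-1-ol F1 as a mixture of C1 epimers. Dess–Martin oxidation (NaHCO3, CH2Cl2) merges both epimers into (5R)-2-bromo-4,4-dimethyl-5-(triisopropylsilyloxy)cyclohex-2-en-1-one F2. CBS reduction of this 2-bromoenone with the (S)-oxazaborolidine and catecholborane (bromoalkenyl arm as the large group) should give (1R,5R)-2-bromo-4,4-dimethyl-5-(triisopropylsilyloxy)cyclohex-2-en-1-ol F3. Acetylation (Ac2O, pyridine, DMAP) comes back to the route at 10.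

2. Step 8. Elimination toward C2, methyl migration from C4 or participation of the C1 acetate may outrun backside attack of bromide at the neopentyl-type C3. Fallback: the displacement is moved to the five-membered ring, where backside attack is easier and no ester is present. Setting out from 6, TBAF in THF gives (1R)-2,2-dimethylcyclopent-3-en-1-ol F4, and Appel bromination (CBr4, PPh3) with inversion gives (4S)-4-bromo-3,3-dimethylcyclopent-1-ene F5. Because alkoxide base would eliminate HBr, dibromocarbene is transferred under neutral conditions from PhHgCBr3 in benzene at 80 °C, giving (1S,3S,5S)-3,6,6-tribromo-2,2-dimethylbicyclo[3.1.0]hexane F6. Ring expansion with AgClO4 in aqueous acetone should deliver water to C1 anti to the C3 bromide, giving (1S,5S)-2,5-dibromo-4,4-dimethylcyclohex-2-en-1-ol F7. Mitsunobu esterification with acetic acid (PPh3, DIAD, THF) inverts C1 and comes back to the route at 12.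

3. Step 12. Configurational purity at C7 may be lost by bromide exchange on the allylic bromide, by ionisation, or by participation of the C1 acetate carbonyl through a six-membered acyloxonium ion. Fallback: the side chain is built with the C1 oxygen as a silyl ether, which cannot participate, and the acetate is restored last. Setting out from 12:
   - K2CO3 in MeOH at 0 °C gives (1R,5S)-2,5-dibromo-4,4-dimethylcyclohex-2-en-1-ol F8.
   - TBSOTf and 2,6-lutidine give (1R,5S)-2,5-dibromo-4,4-dimethylcyclohex-2-en-1-yl tert-butyldimethylsilyl ether F9.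
   - Stille coupling with 13 (Pd(PPh3)4, toluene, 90 °C) gives (1R,5S)-5-bromo-2-(1-ethoxyethenyl)-4,4-dimethylcyclohex-2-en-1-yl tert-butyldimethylsilyl ether F10.
   - NCS in aqueous THF gives (1R,5S)-5-bromo-2-(chloroacetyl)-4,4-dimethylcyclohex-2-en-1-yl tert-butyldimethylsilyl ether F11.
   - CBS reduction with the (R)-oxazaborolidine gives (1R,5S)-5-bromo-2-[(1R)-2-chloro-1-hydroxyethyl]-4,4-dimethylcyclohex-2-en-1-yl tert-butyldimethylsilyl ether F12.
   - Appel bromination gives (1R,5S)-5-bromo-2-[(1S)-1-bromo-2-chloroethyl]-4,4-dimethylcyclohex-2-en-1-yl tert-butyldimethylsilyl ether F13.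
   - HF·pyridine gives (1R,5S)-5-bromo-2-[(1S)-1-bromo-2-chloroethyl]-4,4-dimethylcyclohex-2-en-1-ol F14.
   - Acetylation (Ac2O, 2,6-lutidine, DMAP cat., CH2Cl2, 0 °C) comes back to the route at 17.

**Further compounds**

F1 | step 6 | (5R)-2-bromo-4,4-dimethyl-5-(triisopropylsilyloxy)cyclohex-2-en-1-ol, mixture of C1 epimers | OC1C[C@@H](O[Si](C(C)C)(C(C)C)C(C)C)C(C)(C)C=C1Br
F2 | step 6 | (5R)-2-bromo-4,4-dimethyl-5-(triisopropylsilyloxy)cyclohex-2-en-1-one | O=C1C[C@@H](O[Si](C(C)C)(C(C)C)C(C)C)C(C)(C)C=C1Br
F3 | step 6 | (1R,5R)-2-bromo-4,4-dimethyl-5-(triisopropylsilyloxy)cyclohex-2-en-1-ol | O[C@@H]1C[C@@H](O[Si](C(C)C)(C(C)C)C(C)C)C(C)(C)C=C1Br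
F4 | step 8 | (1R)-2,2-dimethylcyclopent-3-en-1-ol | C1=CC[C@@H](O)C1(C)C
F5 | step 8 | (4S)-4-bromo-3,3-dimethylcyclopent-1-ene | C1=CC[C@H](Br)C1(C)C
F6 | step 8 | (1S,3S,5S)-3,6,6-tribromo-2,2-dimethylbicyclo[3.1.0]hexane | BrC1(Br)[C@H]2C[C@H](Br)C(C)(C)[C@@H]12
F7 | step 8 | (1S,5S)-2,5-dibromo-4,4-dimethylcyclohex-2-en-1-ol | O[C@H]1C[C@H](Br)C(C)(C)C=C1Br
F8 | step 12 | (1R,5S)-2,5-dibromo-4,4-dimethylcyclohex-2-en-1-ol | O[C@@H]1C[C@H](Br)C(C)(C)C=C1Br
F9 | step 12 | (1R,5S)-2,5-dibromo-4,4-dimethylcyclohex-2-en-1-yl tert-butyldimethylsilyl ether | CC(C)(C)[Si](C)(C)O[C@@H]1C[C@H](Br)C(C)(C)C=C1Br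
F10 | step 12 | (1R,5S)-5-bromo-2-(1-ethoxyethenyl)-4,4-dimethylcyclohex-2-en-1-yl tert-butyldimethylsilyl ether | CC(C)(C)[Si](C)(C)O[C@@H]1C[C@H](Br)C(C)(C)C=C1C(=C)OCC
F11 | step 12 | (1R,5S)-5-bromo-2-(chloroacetyl)-4,4-dimethylcyclohex-2-en-1-yl tert-butyldimethylsilyl ether | CC(C)(C)[Si](C)(C)O[C@@H]1C[C@H](Br)C(C)(C)C=C1C(=O)CCl
F12 | step 12 | (1R,5S)-5-bromo-2-[(1R)-2-chloro-1-hydroxyethyl]-4,4-dimethylcyclohex-2-en-1-yl tert-butyldimethylsilyl ether | CC(C)(C)[Si](C)(C)O[C@@H]1C[C@H](Br)C(C)(C)C=C1[C@@H](O)CCl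
F13 | step 12 | (1R,5S)-5-bromo-2-[(1S)-1-bromo-2-chloroethyl]-4,4-dimethylcyclohex-2-en-1-yl tert-butyldimethylsilyl ether | CC(C)(C)[Si](C)(C)O[C@@H]1C[C@H](Br)C(C)(C)C=C1[C@H](Br)CCl
F14 | step 12 | (1R,5S)-5-bromo-2-[(1S)-1-bromo-2-chloroethyl]-4,4-dimethylcyclohex-2-en-1-ol | O[C@@H]1C[C@H](Br)C(C)(C)C=C1[C@H](Br)CCl
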